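**Plan**
- Retrosynthesis: after removal of the C6 acetyl group and two benzyl ethers, the chroman benzene ring (O1, C2 gem-dimethyl, C3 carbinol, C4, C4a, C5–C8, C8a) is cut at C4a–C5 and C7–C8; the future C8–C8a bond is then cut to a 3-vinyl-2-pyrone and a δ-lactone enol phosphate.
- Enabling feature: C5, C6 and C7 form a malonyl unit, while C4a, C8a and C8 are the β-carbon, the oxygen-bearing carbon and the α'-methylene of a 6-alkyl-3,4-dihydro-2H-pyran whose ring oxygen is already O1; a double C-acylation with malonyl dichloride can therefore build the arene.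
- Forward order: the 2-pyrone ring is made first (lactonisation of a 3,5-diketo ester), the oxane ring second (Baeyer–Villiger ring expansion of a cyclopentanone), the two are joined by B-alkyl Suzuki coupling, and the benzene ring is closed last; C-acetylation and hydrogenolysis finish the synthesis.
- Stereochemistry: the single stereocentre (C3, R) comes from a Corey–Bakshi–Shibata monoreduction of 2,2-dimethylcyclopentane-1,3-dione and is never again a reacting centre.

Key step: step 11

Remark: C3 is read as (R) from the SMILES; the chroman numbering above is used throughout, and all reagents named in the steps are taken as commercial.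

**Route**

Step 1
Reactants: 1 methyl 3-oxopentanoate; 2 N-methoxy-N-methylpropanamide
Product: 3 methyl 4-methyl-3,5-dioxoheptanoate
Conditions: NaH, THF, 0 °C; n-BuLi, 0 °C; 2, 0 °C → rt; aq. HCl
Reagents that add atoms: none
Why: Claisen-type γ-acylation of the β-keto ester dianion at C4 by the N-methoxy-N-methyl amide should give the 3,5-diketo ester, because the chelated tetrahedral adduct survives until the acidic quench and so prevents proton transfer and over-addition.

Step 2
Reactants: 3 methyl 4-methyl-3,5-dioxoheptanoate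
Product: 4 6-ethyl-4-hydroxy-5-methyl-2H-pyran-2-one
Conditions: DBU, toluene, 80 °C; aq. HCl
Reagents that add atoms: none
Why: Base-mediated lactonisation of the 3,5-diketo ester (enol oxygen of the C5 ketone onto the ester, 6-exo-trig) followed by enolisation is the standard route to 5,6-dialkyl-4-hydroxy-2-pyrones.

Step 3
Reactants: 4 6-ethyl-4-hydroxy-5-methyl-2H-pyran-2-one
Product: 5 3-bromo-6-ethyl-4-hydroxy-5-methyl-2H-pyran-2-one
Conditions: NBS, CH2Cl2, 0 °C → rt, dark
Reagents that add atoms: N-bromosuccinimide, O=C1CCC(=O)N1Br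
Why: Electrophilic bromination of the enolic C3–H, the only free ring position of the 4-hydroxy-2-pyrone, should be regiospecific and also blocks C3 against C-benzylation in the next step.

Step 4
Reactants: 5 3-bromo-6-ethyl-4-hydroxy-5-methyl-2H-pyran-2-one; 6 benzyl bromide
Product: 7 4-(benzyloxy)-3-bromo-6-ethyl-5-methyl-2H-pyran-2-one
Conditions: K2CO3, DMF, 40 °C
Reagents that add atoms: none
Why: Williamson O-alkylation of the vinylogous acid under K2CO3/DMF should occur at O4 to give the 4-alkoxy-2-pyrone, C-alkylation being excluded by the bromine.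

Step 5
Reactants: 7 4-(benzyloxy)-3-bromo-6-ethyl-5-methyl-2H-pyran-2-one
Product: 8 4-(benzyloxy)-3-ethenyl-6-ethyl-5-methyl-2H-pyran-2-one
Conditions: vinylboronic acid pinacol ester, PdCl2(dppf)·CH2Cl2 (5 mol %), K2CO3, 1,4-dioxane/H2O, 80 °C
Reagents that add atoms: vinylboronic acid pinacol ester, C=CB1OC(C)(C)C(C)(C)O1
Why: Suzuki–Miyaura coupling at the C3–Br bond of the 4-alkoxy-2-pyrone, a vinylogous α-bromo ester that adds readily to zerovalent palladium, should install the vinyl group.

Step 6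
Reactants: 9 2,2-dimethylcyclopentane-1,3-dione
Product: 10 (3R)-3-hydroxy-2,2-dimethylcyclopentan-1-one
Conditions: (S)-2-methyl-CBS-oxazaborolidine (0.1 equiv), catecholborane (1.1 equiv), toluene, −78 → −40 °C; MeOH, then aq. NaOH wash
Reagents that add atoms: none
Why: Corey–Bakshi–Shibata reduction of one of the two homotopic carbonyl groups; with the quaternary C2 as the large and the ring CH2 as the small substituent, the (S)-oxazaborolidine should deliver hydride so as to set the (R)-carbinol, which becomes C3 of the chroman.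

Step 7
Reactants: 10 (3R)-3-hydroxy-2,2-dimethylcyclopentan-1-one
Product: 11 (3R)-3-(benzyloxy)-2,2-dimethylcyclopentan-1-one
Conditions: benzyl 2,2,2-trichloroacetimidate, TfOH (5 mol %), CH2Cl2/cyclohexane, 0 °C → rt
Reagents that add atoms: benzyl 2,2,2-trichloroacetimidate, N=C(OCc1ccccc1)C(Cl)(Cl)Cl
Why: Acid-catalysed benzylation with the trichloroacetimidate avoids the retro-aldol cleavage that alkoxide formation would invite in this β-hydroxy ketone, and elimination is impossible because the α-carbon is quaternary.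

Step 8
Reactants: 11 (3R)-3-(benzyloxy)-2,2-dimethylcyclopentan-1-one
Product: 12 (5R)-5-(benzyloxy)-6,6-dimethyloxan-2-one
Conditions: mCPBA, NaHCO3, CH2Cl2, rt
Reagents that add atoms: 3-chloroperoxybenzoic acid, OOC(=O)c1cccc(Cl)c1
Why: Baeyer–Villiger oxidation with migration of the more substituted (quaternary) α-carbon should insert oxygen between the carbonyl and the gem-dimethyl carbon, creating the future O1–C2 bond with retention and without touching the carbinol centre.

Step 9
Reactants: 12 (5R)-5-(benzyloxy)-6,6-dimethyloxan-2-one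
Product: 13 (5R)-5-(benzyloxy)-6,6-dimethyl-5,6-dihydro-4H-pyran-2-yl diphenyl phosphate
Conditions: KN(SiMe3)2, (PhO)2P(O)Cl, THF/HMPA, −78 °C
Reagents that add atoms: diphenyl chlorophosphate, O=P(Cl)(Oc1ccccc1)Oc1ccccc1
Why: O-Phosphorylation of the lactone potassium enolate should give the ketene acetal phosphate, the standard electrophile for turning δ-lactones into 6-substituted 3,4-dihydro-2H-pyrans by cross-coupling.

Step 10
Reactants: 8 4-(benzyloxy)-3-ethenyl-6-ethyl-5-methyl-2H-pyran-2-one; 13 (5R)-5-(benzyloxy)-6,6-dimethyl-5,6-dihydro-4H-pyran-2-yl diphenyl phosphate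
Product: 15 4-(benzyloxy)-3-{2-[(5R)-5-(benzyloxy)-6,6-dimethyl-5,6-dihydro-4H-pyran-2-yl]ethyl}-6-ethyl-5-methyl-2H-pyran-2-one, via B-alkyl-9-BBN adduct 14 (not isolated)
Conditions: 8, 9-BBN, THF, 0 °C → rt; then 13, Pd(PPh3)4 (10 mol %), aq. NaHCO3, DMF, 50 °C
Reagents that add atoms: none
Why: Anti-Markovnikov hydroboration of the terminal vinyl group followed by B-alkyl Suzuki–Miyaura coupling of the primary alkylborane with the ketene acetal phosphate should form the sp3–sp2 bond (future C8–C8a) under weakly basic conditions that spare the pyrone and the enol ether.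

Step 11
Reactants: 15 4-(benzyloxy)-3-{2-[(5R)-5-(benzyloxy)-6,6-dimethyl-5,6-dihydro-4H-pyran-2-yl]ethyl}-6-ethyl-5-methyl-2H-pyran-2-one; 16 malonyl dichloride
Product: 18 4-(benzyloxy)-3-{[(3R)-3-(benzyloxy)-5,7-dihydroxy-2,2-dimethyl-3,4-dihydro-2H-chromen-8-yl]methyl}-6-ethyl-5-methyl-2H-pyran-2-one, via C4a-acylated enol ether acid chloride 17 (not isolated)
Conditions: 16 (1.1 equiv), 2,6-di-tert-butyl-4-methylpyridine (2.5 equiv), CH2Cl2, −78 °C → rt; aq. NaHCO3
Reagents that add atoms: none
Why: Proposed new method: malonyl dichloride (or the chlorocarbonylketene in equilibrium with it) C-acylates the enol ether β-carbon C4a, and proton loss from the oxocarbenium ion gives the β-alkoxy enone acid chloride 17; its extended enol (enol ether shifted to C8a=C8 by loss of a C8 methylene proton) then attacks the pendant acyl chloride at carbon to form C7–C8, and the cyclohexenetrione tautomerises irreversibly to the 5,7-dihydroxy arene. The closest known reaction is the Effenberger cyclisation of enol ethers with malonyl dichloride, which stops at bicyclo[3.3.1]nonanetriones because the bridgehead cannot enolise, together with the related pyrone synthesis from silyl enol ethers, where the second acylation goes to oxygen. The benzene ring closes in a 6-(enolendo)-exo-trig acylation (equivalently a 6π electrocyclisation of the dienylketene formed from 17 by loss of HCl), the only ring size the three-carbon unit allows. No stereocentre is formed, and the C3 carbinol centre is two bonds away from the reacting atoms and cannot epimerise. The step needs C,C- instead of C,O-diacylation and survival of the acid-labile enol ether: O1 is a ring ether oxygen that cannot be acylated without C–O cleavage, the pyrone has no free ring carbon, the hindered pyridine takes up HCl, and the β-benzyloxy group disfavours ionisation of the tertiary C2–O1 bond. Aromatisation supplies a driving force that the bicyclic precedent lacks.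

Step 12
Reactants: 18 4-(benzyloxy)-3-{[(3R)-3-(benzyloxy)-5,7-dihydroxy-2,2-dimethyl-3,4-dihydro-2H-chromen-8-yl]methyl}-6-ethyl-5-methyl-2H-pyran-2-one
Product: 19 3-{[(3R)-6-acetyl-3-(benzyloxy)-5,7-dihydroxy-2,2-dimethyl-3,4-dihydro-2H-chromen-8-yl]methyl}-4-(benzyloxy)-6-ethyl-5-methyl-2H-pyran-2-one
Conditions: Ac2O (1.2 equiv), BF3·OEt2, CH2Cl2, 0 °C → rt; aq. NaOAc
Reagents that add atoms: acetic anhydride, CC(=O)OC(C)=O
Why: Friedel–Crafts C-acylation of the phloroglucinol-type ring should occur at C6, its only unsubstituted carbon, the two flanking hydroxyl groups binding boron and directing the acyl group to carbon (any aryl acetate formed first undergoing Fries-type transfer).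

Step 13
Reactants: 19 3-{[(3R)-6-acetyl-3-(benzyloxy)-5,7-dihydroxy-2,2-dimethyl-3,4-dihydro-2H-chromen-8-yl]methyl}-4-(benzyloxy)-6-ethyl-5-methyl-2H-pyran-2-one
Product: 20 3-{[(3R)-6-acetyl-3,5,7-trihydroxy-2,2-dimethyl-3,4-dihydro-2H-chromen-8-yl]methyl}-6-ethyl-4-hydroxy-5-methyl-2H-pyran-2-one
Conditions: H2 (1 atm), Pd(OH)2/C, EtOAc/EtOH, rt
Reagents that add atoms: none
Why: Hydrogenolysis should cleave the alkyl benzyl ether and the vinylogous benzyl ester, while the hydrogen-bonded aryl ketone and the tetrasubstituted pyrone double bonds are not reduced under these conditions.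

**Compound list**

1 | methyl 3-oxopentanoate | CCC(=O)CC(=O)OC | starting material
2 | N-methoxy-N-methylpropanamide | CCC(=O)N(C)OC | starting material
3 | methyl 4-methyl-3,5-dioxoheptanoate (racemic, enolisable) | CCC(=O)C(C)C(=O)CC(=O)OC | intermediate
4 | 6-ethyl-4-hydroxy-5-methyl-2H-pyran-2-one | CCc1oc(=O)cc(O)c1C | intermediate
5 | 3-bromo-6-ethyl-4-hydroxy-5-methyl-2H-pyran-2-one | CCc1oc(=O)c(Br)c(O)c1C | intermediate
6 | benzyl bromide | BrCc1ccccc1 | starting material
7 | 4-(benzyloxy)-3-bromo-6-ethyl-5-methyl-2H-pyran-2-one | CCc1oc(=O)c(Br)c(OCc2ccccc2)c1C | intermediate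
8 | 4-(benzyloxy)-3-ethenyl-6-ethyl-5-methyl-2H-pyran-2-one | CCc1oc(=O)c(C=C)c(OCc2ccccc2)c1C | intermediate
9 | 2,2-dimethylcyclopentane-1,3-dione | CC1(C)C(=O)CCC1=O | starting material
10 | (3R)-3-hydroxy-2,2-dimethylcyclopentan-1-one | O=C1CC[C@@H](O)C1(C)C | intermediate
11 | (3R)-3-(benzyloxy)-2,2-dimethylcyclopentan-1-one | O=C1CC[C@@H](OCc2ccccc2)C1(C)C | intermediate
12 | (5R)-5-(benzyloxy)-6,6-dimethyloxan-2-one | O=C1CC[C@@H](OCc2ccccc2)C(C)(C)O1 | intermediate
13 | (5R)-5-(benzyloxy)-6,6-dimethyl-5,6-dihydro-4H-pyran-2-yl diphenyl phosphate | O=P(OC1=CC[C@@H](OCc2ccccc2)C(C)(C)O1)(Oc1ccccc1)Oc1ccccc1 | intermediate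
14 | 4-(benzyloxy)-3-[2-(9-borabicyclo[3.3.1]nonan-9-yl)ethyl]-6-ethyl-5-methyl-2H-pyran-2-one | CCc1oc(=O)c(CCB2C3CCCC2CCC3)c(OCc2ccccc2)c1C | intermediate (not isolated)
15 | 4-(benzyloxy)-3-{2-[(5R)-5-(benzyloxy)-6,6-dimethyl-5,6-dihydro-4H-pyran-2-yl]ethyl}-6-ethyl-5-methyl-2H-pyran-2-one | CCc1oc(=O)c(CCC2=CC[C@@H](OCc3ccccc3)C(C)(C)O2)c(OCc2ccccc2)c1C | intermediate
16 | malonyl dichloride | O=C(Cl)CC(=O)Cl | starting material
17 | 4-(benzyloxy)-3-{2-[(5R)-5-(benzyloxy)-3-(3-chloro-3-oxopropanoyl)-6,6-dimethyl-5,6-dihydro-4H-pyran-2-yl]ethyl}-6-ethyl-5-methyl-2H-pyran-2-one | CCc1oc(=O)c(CCC2=C(C(=O)CC(=O)Cl)C[C@@H](OCc3ccccc3)C(C)(C)O2)c(OCc2ccccc2)c1C | intermediate (not isolated)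
18 | 4-(benzyloxy)-3-{[(3R)-3-(benzyloxy)-5,7-dihydroxy-2,2-dimethyl-3,4-dihydro-2H-chromen-8-yl]methyl}-6-ethyl-5-methyl-2H-pyran-2-one | CCc1oc(=O)c(Cc2c(O)cc(O)c3c2OC(C)(C)[C@H](OCc2ccccc2)C3)c(OCc2ccccc2)c1C | intermediate
19 | 3-{[(3R)-6-acetyl-3-(benzyloxy)-5,7-dihydroxy-2,2-dimethyl-3,4-dihydro-2H-chromen-8-yl]methyl}-4-(benzyloxy)-6-ethyl-5-methyl-2H-pyran-2-one | CCc1oc(=O)c(Cc2c(O)c(C(C)=O)c(O)c3c2OC(C)(C)[C@H](OCc2ccccc2)C3)c(OCc2ccccc2)c1C | intermediate
20 | 3-{[(3R)-6-acetyl-3,5,7-trihydroxy-2,2-dimethyl-3,4-dihydro-2H-chromen-8-yl]methyl}-6-ethyl-4-hydroxy-5-methyl-2H-pyran-2-one | CCc1oc(=O)c(Cc2c(O)c(C(C)=O)c(O)c3c2OC(C)(C)[C@H](O)C3)c(O)c1C | target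

**Step count and risks**

Total: 13 steps. Longest linear sequence: 9 steps (steps 1–5 and 10–13, from methyl 3-oxopentanoate).

Steps most likely to fail:

1. Step 11 (proposed new method). The liberated HCl may protonate the enol ether, leading to hydration or to ionisation of the tertiary C2–O1 bond. The sequence may also stop after the first acylation, if the vinylogous ester does not enolise toward C8, and malonyl dichloride may oligomerise. The fallback uses known chemistry, takes the benzene ring from commercial 2,4,6-trihydroxyacetophenone, sets out from pyrone 4 and returns to the route at 20. Condensation of the acetophenone with 3-methylbut-2-enal (ethylenediammonium diacetate, toluene, reflux; Knoevenagel condensation and oxa-6π closure through the non-chelated para hydroxyl, with removal of any 8-acetyl isomer) should give 1-(5,7-dihydroxy-2,2-dimethyl-2H-chromen-6-yl)ethan-1-one F1. Benzylation with 6 (K2CO3, DMF, 60 °C) should give 1-[5,7-bis(benzyloxy)-2,2-dimethyl-2H-chromen-6-yl]ethan-1-one F2. Jacobsen epoxidation (aq. NaOCl, 4-phenylpyridine N-oxide, CH2Cl2, 0 °C) would use the enantiomer of N,N'-bis(3,5-di-tert-butylsalicylidene)-1,2-cyclohexanediaminomanganese chloride that delivers (3R,4R)-6-acetyl-5,7-bis(benzyloxy)-3,4-epoxy-2,2-dimethylchromane F3. Hydrogenolysis (H2, Pd/C, EtOAc) should open the benzylic C4–O bond and remove both benzyl groups to give 1-[(3R)-3,5,7-trihydroxy-2,2-dimethyl-3,4-dihydro-2H-chromen-6-yl]ethan-1-one F4. Pyrone 4 and N,N-dimethylmethyleneiminium iodide (MeCN, rt) should give the Mannich base 3-[(dimethylamino)methyl]-6-ethyl-4-hydroxy-5-methyl-2H-pyran-2-one F5. Warming F5 with F4 (dioxane, 80 °C) should alkylate C8, the only free aromatic carbon of F4, with loss of dimethylamine and give 20.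

2. Step 10. Hydroboration of the electron-poor 3-vinylpyrone may be incomplete or misdirected, the alkylborane may undergo protodeboronation, and the ketene acetal phosphate may hydrolyse before transmetalation. The fallback replaces hydroboration and palladium by carbonyl chemistry, sets out from lactone 12 and hydroxypyrone 4, and returns at 15. Addition of CH2=CHMgBr to 12 (THF, −78 °C) should give (6R)-6-(benzyloxy)-7-hydroxy-7-methyloct-1-en-3-one F6. Michael addition of 4 (Et3N cat., MeCN, rt) should give 3-[(6R)-6-(benzyloxy)-7-hydroxy-7-methyl-3-oxooctyl]-6-ethyl-4-hydroxy-5-methyl-2H-pyran-2-one F7. O-Benzylation with 6 (K2CO3, DMF) should give 4-(benzyloxy)-3-[(6R)-6-(benzyloxy)-7-hydroxy-7-methyl-3-oxooctyl]-6-ethyl-5-methyl-2H-pyran-2-one F8. Acid-catalysed cyclodehydration (PPTS, toluene, reflux, water removal) should close the tertiary hydroxyl onto the ketone and dehydrate the lactol to the endocyclic enol ether 15.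

3. Step 12. The Lewis acid may cause loss or transfer of benzyl groups and cleavage of the methylene bridge in competition with C-acetylation. The fallback brings in the acetyl group without acid, sets out from 18 and returns at 19. Bromination of the only free ring carbon (NBS, 1 equiv, CH2Cl2, −78 °C) should give 4-(benzyloxy)-3-{[(3R)-3-(benzyloxy)-6-bromo-5,7-dihydroxy-2,2-dimethyl-3,4-dihydro-2H-chromen-8-yl]methyl}-6-ethyl-5-methyl-2H-pyran-2-one F9. Stille coupling with tributyl(1-ethoxyvinyl)stannane (Pd(PPh3)4, toluene, 90 °C) should give 4-(benzyloxy)-3-{[(3R)-3-(benzyloxy)-6-(1-ethoxyethenyl)-5,7-dihydroxy-2,2-dimethyl-3,4-dihydro-2H-chromen-8-yl]methyl}-6-ethyl-5-methyl-2H-pyran-2-one F10. Mild hydrolysis of the enol ether (1 M HCl, THF, rt) should give 19.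

**Further compounds**

F1 | step 11 | 1-(5,7-dihydroxy-2,2-dimethyl-2H-chromen-6-yl)ethan-1-one | CC(=O)c1c(O)cc2OC(C)(C)C=Cc2c1O
F2 | step 11 | 1-[5,7-bis(benzyloxy)-2,2-dimethyl-2H-chromen-6-yl]ethan-1-one | CC(=O)c1c(OCc2ccccc2)cc2OC(C)(C)C=Cc2c1OCc1ccccc1
F3 | step 11 | (3R,4R)-6-acetyl-5,7-bis(benzyloxy)-3,4-epoxy-2,2-dimethylchromane | CC(=O)c1c(OCc2ccccc2)cc2OC(C)(C)[C@@H]3O[C@@H]3c2c1OCc1ccccc1
F4 | step 11 | 1-[(3R)-3,5,7-trihydroxy-2,2-dimethyl-3,4-dihydro-2H-chromen-6-yl]ethan-1-one | CC(=O)c1c(O)cc2OC(C)(C)[C@H](O)Cc2c1O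
F5 | step 11 | 3-[(dimethylamino)methyl]-6-ethyl-4-hydroxy-5-methyl-2H-pyran-2-one | CCc1oc(=O)c(CN(C)C)c(O)c1C
F6 | step 10 | (6R)-6-(benzyloxy)-7-hydroxy-7-methyloct-1-en-3-one | C=CC(=O)CC[C@@H](OCc1ccccc1)C(C)(C)O
F7 | step 10 | 3-[(6R)-6-(benzyloxy)-7-hydroxy-7-methyl-3-oxooctyl]-6-ethyl-4-hydroxy-5-methyl-2H-pyran-2-one | CCc1oc(=O)c(CCC(=O)CC[C@@H](OCc2ccccc2)C(C)(C)O)c(O)c1C
F8 | step 10 | 4-(benzyloxy)-3-[(6R)-6-(benzyloxy)-7-hydroxy-7-methyl-3-oxooctyl]-6-ethyl-5-methyl-2H-pyran-2-one | CCc1oc(=O)c(CCC(=O)CC[C@@H](OCc2ccccc2)C(C)(C)O)c(OCc2ccccc2)c1C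
F9 | step 12 | 4-(benzyloxy)-3-{[(3R)-3-(benzyloxy)-6-bromo-5,7-dihydroxy-2,2-dimethyl-3,4-dihydro-2H-chromen-8-yl]methyl}-6-ethyl-5-methyl-2H-pyran-2-one | CCc1oc(=O)c(Cc2c(O)c(Br)c(O)c3c2OC(C)(C)[C@H](OCc2ccccc2)C3)c(OCc2ccccc2)c1C
F10 | step 12 | 4-(benzyloxy)-3-{[(3R)-3-(benzyloxy)-6-(1-ethoxyethenyl)-5,7-dihydroxy-2,2-dimethyl-3,4-dihydro-2H-chromen-8-yl]methyl}-6-ethyl-5-methyl-2H-pyran-2-one | CCc1oc(=O)c(Cc2c(O)c(C(=C)OCC)c(O)c3c2OC(C)(C)[C@H](OCc2ccccc2)C3)c(OCc2ccccc2)c1C
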